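**Retrosynthetic overview**

1. Ring numbering used here: C1 = carbinol carbon (OH and side chain), C2, C3, C4 = C(Br)CH3, C5 = CHCl, C6. The side chain is grown last from a C1 ethynyl group: (R)-carbinol ← CBS reduction of an isopropenyl ketone ← ruthenium-catalysed alkyne/allylic alcohol coupling.
2. C4–Br/C5–Cl ← tertiary chlorohydrin (bromination with retention through a chlorine-bridged cation) ← hydroxyl-directed cis-epoxide of (S)-1-ethynyl-4-methylcyclohex-3-en-1-ol. The slim ethynyl group lets the C1 oxygen sit equatorial, so both halides can enter axially (relay C1 → C5 → C4).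
3. The only ring, the cyclohexene, is closed once, by ring-closing metathesis at C4=C5 of an acyclic dienol.
4. Key disconnection at C2–C3 and C5–C6: the dienol ← one-flask union of a methallyl nucleophile, a vinyl nucleophile and an enantiopure 2-alkynylglycidyl tosylate (Sharpless epoxidation sets C1).
5. Enabling feature: C1 is a fully substituted carbinol carbon flanked in the ring by two CH2 groups (C2 and C6), a 2-substituted glycerol unit. As an oxirane/CH2OTs pair its two CH2 termini become electrophilic one after the other, so the order of addition writes the configuration of C1.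

Key step: step 3

Remark on the chemistry: vinyllithium 8 is taken to be made in a second flask from 7 and n-BuLi and transferred by cannula; this is counted as part of step 3.

**Route**

Step 1
Reactants: 1 2-bromoprop-2-en-1-ol; 2 ethynyltrimethylsilane
Product: 3 2-[(trimethylsilyl)ethynyl]prop-2-en-1-ol
Conditions: PdCl2(PPh3)2 (cat.), CuI (cat.), i-Pr2NH, THF, 23 °C
Reagents that add atoms: none
Why: Sonogashira coupling of a 2-bromoalkene with a terminal alkyne, which tolerates the free allylic alcohol and creates no stereocenter.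

Step 2
Reactants: 3 2-[(trimethylsilyl)ethynyl]prop-2-en-1-ol
Product: 5 [(2S)-2-[(trimethylsilyl)ethynyl]oxiran-2-yl]methyl 4-methylbenzenesulfonate, via epoxy alcohol 4 (not isolated)
Conditions: Ti(OiPr)4 (cat.), diisopropyl D-tartrate (cat.), t-BuOOH, 4 Å molecular sieves, CH2Cl2, −20 °C; then P(OMe)3; then TsCl, Et3N, 4-(dimethylamino)pyridine (cat.), −10 °C
Reagents that add atoms: tert-butyl hydroperoxide CC(C)(C)OO; 4-methylbenzenesulfonyl chloride Cc1ccc(cc1)S(=O)(=O)Cl
Why: Sharpless asymmetric epoxidation with in situ sulfonylation; the D-tartrate catalyst should deliver oxygen to the alkene face that gives the (R)-epoxy alcohol 4 (catalyst control, same sense as (R)-glycidol from allyl alcohol), and the sensitive 2-substituted glycidol is trapped as its stable tosylate, whose change of descriptor to (S) is only a change of priorities.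

Step 3
Reactants: 5 [(2S)-2-[(trimethylsilyl)ethynyl]oxiran-2-yl]methyl 4-methylbenzenesulfonate; 6 (2-methylprop-2-en-1-yl)magnesium chloride; 7 tetraethenylstannane
Product: 11 (4S)-7-methyl-4-[(trimethylsilyl)ethynyl]octa-1,7-dien-4-ol, via vinyllithium 8 (not isolated), via chloromagnesium alkoxide 9 (not isolated), via relayed oxirane 10 (not isolated)
Conditions: 6 (1.0 equiv), THF, −40 → 23 °C; then −78 °C, 8 (from 7, n-BuLi), BF3·OEt2, −78 → −40 °C; aq. NH4Cl
Reagents that add atoms: none
Why: Three-component linchpin coupling by two successive SN2 oxirane openings: the allylic Grignard reagent 6 opens the strained, magnesium-activated oxirane of 5 at its CH2 (this carbon becomes C2, new bond C2–C3), the tertiary alkoxide 9 then displaces the neighbouring tosylate to unveil oxirane 10, and BF3-activated vinyllithium 8 opens 10 at its CH2 (this carbon becomes C6, new bond C5–C6). The closest known reaction types are the opening of glycidyl arenesulfonates at the oxirane carbon by organometallic reagents with subsequent ring closure, one-flask epihalohydrin couplings with two different carbon nucleophiles, and BF3-mediated openings of oxiranes by alkenyllithium reagents. The only ring closed is the transient oxirane of 10 (3-exo-tet); no ring of the target is formed in this step. No new stereocenter is created: the configuration set in step 2 is carried into C1, and its sense in 11 (S) follows only from which CH2 arm meets which nucleophile, that is from the order of addition. The step needs site selectivity (oxirane CH2 before the sulfonate-bearing CH2, primary before fully substituted oxirane carbon, SN2 before SN2'), which is secured because only the oxirane carbon is strained while the CH2OTs carbon is hindered by the adjacent fully substituted centre, because copper is left out so that the alkynyl oxiranes are not opened in the SN2' sense, and because the alkynyl group disfavours a cation at C1 under BF3. Chemoselectivity between the two nucleophiles is automatic, since the second electrophile exists only after the first has been consumed.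

Step 4
Reactants: 11 (4S)-7-methyl-4-[(trimethylsilyl)ethynyl]octa-1,7-dien-4-ol
Product: 13 (1S)-1-ethynyl-4-methylcyclohex-3-en-1-ol, via silylalkyne 12 (not isolated)
Conditions: second-generation Grubbs catalyst RuCl2(=CHPh)(H2IMes)(PCy3) (cat.), CH2Cl2, 40 °C; then K2CO3 (cat.), MeOH, 23 °C
Reagents that add atoms: none
Why: Ring-closing metathesis of the monosubstituted with the 1,1-disubstituted alkene closes the six-membered ring as the trisubstituted C4=C5 cycloalkene (the carbene formed at the allyl terminus could reach the hindered silylalkyne only through a four-membered ring, so enyne metathesis should not compete), and base-catalysed methanolysis then removes the C-silyl group; C1 is untouched.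

Step 5
Reactants: 13 (1S)-1-ethynyl-4-methylcyclohex-3-en-1-ol
Product: 14 (1S,3S,6R)-3-ethynyl-6-methyl-7-oxabicyclo[4.1.0]heptan-3-ol
Conditions: VO(acac)2 (cat.), t-BuOOH, CH2Cl2, 0 → 23 °C
Reagents that add atoms: tert-butyl hydroperoxide CC(C)(C)OO
Why: Vanadium-catalysed hydroxyl-directed epoxidation of a homoallylic cyclohex-3-en-1-ol (the reaction type known for terpinen-4-ol), in which the metal-bound C1 alkoxide delivers oxygen to the ring alkene on its own face (substrate control, epoxide cis to OH) while the alkyne is inert.

Step 6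
Reactants: 14 (1S,3S,6R)-3-ethynyl-6-methyl-7-oxabicyclo[4.1.0]heptan-3-ol
Product: 15 triethyl{[(1S,3S,6R)-3-ethynyl-6-methyl-7-oxabicyclo[4.1.0]heptan-3-yl]oxy}silane
Conditions: Et3SiOTf, 2,6-lutidine, CH2Cl2, −78 °C
Reagents that add atoms: triethylsilyl trifluoromethanesulfonate CC[Si](CC)(CC)OS(=O)(=O)C(F)(F)F
Why: O-Silylation of the tertiary alcohol with a silyl triflate and a hindered base at low temperature, which the epoxide should survive; the ether keeps the C1 oxygen from attacking C4 across the ring and from reacting with the halogenating agents of steps 7 and 8.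

Step 7
Reactants: 15 triethyl{[(1S,3S,6R)-3-ethynyl-6-methyl-7-oxabicyclo[4.1.0]heptan-3-yl]oxy}silane
Product: 16 (1R,2R,4S)-2-chloro-4-ethynyl-1-methyl-4-[(triethylsilyl)oxy]cyclohexan-1-ol
Conditions: Li2CuCl4, THF, 0 → 23 °C; aq. NH4Cl
Reagents that add atoms: dilithium tetrachlorocuprate [Li+].[Li+].Cl[Cu-2](Cl)(Cl)Cl
Why: SN2-type epoxide opening by soft chloride at the secondary carbon C5 with inversion (the regiochemistry known for tetrahalometalate openings of 1-methylcyclohexene oxide); in the chair with the silyloxy group equatorial and the slim ethynyl group axial this is also the trans-diaxial (Fürst–Plattner) opening, so chlorine ends trans to the C1 oxygen and the tertiary C4 hydroxyl cis to it.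

Step 8
Reactants: 16 (1R,2R,4S)-2-chloro-4-ethynyl-1-methyl-4-[(triethylsilyl)oxy]cyclohexan-1-ol
Product: 17 {[(1S,3R,4R)-4-bromo-3-chloro-1-ethynyl-4-methylcyclohexyl]oxy}triethylsilane
Conditions: SOBr2, 2,6-di-tert-butyl-4-methylpyridine, CH2Cl2, −40 → 0 °C
Reagents that add atoms: thionyl bromide O=S(Br)Br
Why: Substitution of the tertiary alcohol through its bromosulfite with neighbouring-group participation (the classical retentive conversion of trans-2-halocycloalkanols into trans-1,2-dihalides): the axial C4–O bond is antiperiplanar to the axial C5–Cl bond, ionisation gives a chlorine-bridged cation, and bromide opens it at the tertiary carbon from the face the oxygen left, so C4 keeps its configuration and bromine ends trans to chlorine.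

Step 9
Reactants: 18 2-methylprop-2-enal; 19 ethenylmagnesium bromide
Product: 20 2-methylpenta-1,4-dien-3-ol (racemic)
Conditions: THF, −78 → 0 °C; aq. NH4Cl
Reagents that add atoms: none
Why: 1,2-Addition of a vinyl Grignard reagent to an α-substituted enal; the carbinol center is racemic and is erased in step 10.

Step 10
Reactants: 17 {[(1S,3R,4R)-4-bromo-3-chloro-1-ethynyl-4-methylcyclohexyl]oxy}triethylsilane; 20 2-methylpenta-1,4-dien-3-ol
Product: 22 6-{(1S,3R,4R)-4-bromo-3-chloro-4-methyl-1-[(triethylsilyl)oxy]cyclohexyl}-2-methylhepta-1,6-dien-3-one, via enol 21 (not isolated)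
Conditions: [CpRu(MeCN)3]PF6 (cat.), acetone, 23 °C
Reagents that add atoms: none
Why: Ruthenium-catalysed Alder-ene type coupling of a terminal alkyne with an allylic alcohol, which joins the internal alkyne carbon to the vinyl terminus of 20 through a ruthenacyclopentene, leaves the 1,1-disubstituted alkene on the carbon next to C1 and releases an enol that tautomerises to the ketone; the bulky fully substituted propargylic carbon should favour the branched isomer, and the isopropenyl group of 20, the alkyl halides and the silyl ether are spectators.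

Step 11
Reactants: 22 6-{(1S,3R,4R)-4-bromo-3-chloro-4-methyl-1-[(triethylsilyl)oxy]cyclohexyl}-2-methylhepta-1,6-dien-3-one
Product: 23 (3R)-6-{(1S,3R,4R)-4-bromo-3-chloro-4-methyl-1-[(triethylsilyl)oxy]cyclohexyl}-2-methylhepta-1,6-dien-3-ol
Conditions: (S)-2-methyl-CBS-oxazaborolidine (cat.), catecholborane, toluene, −78 °C
Reagents that add atoms: none
Why: Corey–Bakshi–Shibata reduction, in which the α-branched alkenyl (isopropenyl) group acts as the large and the CH2 chain as the small ketone substituent, so that the (S)-catalyst should give the (R)-allylic alcohol (catalyst control), while catecholborane at low temperature reduces the carbonyl in the 1,2 sense without hydroborating the alkenes.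

Step 12
Reactants: 23 (3R)-6-{(1S,3R,4R)-4-bromo-3-chloro-4-methyl-1-[(triethylsilyl)oxy]cyclohexyl}-2-methylhepta-1,6-dien-3-ol
Product: 24 (1S,3R,4R)-4-bromo-3-chloro-1-[(5R)-5-hydroxy-6-methylhepta-1,6-dien-2-yl]-4-methylcyclohexan-1-ol
Conditions: HF·pyridine, THF, 0 °C
Reagents that add atoms: none
Why: Fluoride-mediated cleavage of the tertiary triethylsilyl ether under buffered, non-basic conditions that should leave the tertiary bromide, the secondary chloride and both allylic alcohols untouched.

**Compound list**

1 | 2-bromoprop-2-en-1-ol | C=C(Br)CO | starting material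
2 | ethynyltrimethylsilane | C#C[Si](C)(C)C | starting material
3 | 2-[(trimethylsilyl)ethynyl]prop-2-en-1-ol | C=C(CO)C#C[Si](C)(C)C | intermediate
4 | [(2R)-2-[(trimethylsilyl)ethynyl]oxiran-2-yl]methanol | C[Si](C)(C)C#C[C@@]1(CO)CO1 | intermediate (not isolated)
5 | [(2S)-2-[(trimethylsilyl)ethynyl]oxiran-2-yl]methyl 4-methylbenzenesulfonate | C[Si](C)(C)C#C[C@@]1(COS(=O)(=O)c2ccc(C)cc2)CO1 | intermediate
6 | (2-methylprop-2-en-1-yl)magnesium chloride | C=C(C)C[Mg]Cl | starting material
7 | tetraethenylstannane | C=C[Sn](C=C)(C=C)C=C | starting material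
8 | vinyllithium (ethenyllithium) | [Li]C=C | intermediate (not isolated)
9 | chloromagnesium (2R)-5-methyl-1-[(4-methylbenzenesulfonyl)oxy]-2-[(trimethylsilyl)ethynyl]hex-5-en-2-olate | C[Si](C)(C)C#C[C@@](O[Mg]Cl)(COS(=O)(=O)c1ccc(C)cc1)CCC(C)=C | intermediate (not isolated)
10 | (2R)-2-(3-methylbut-3-en-1-yl)-2-[(trimethylsilyl)ethynyl]oxirane | C[Si](C)(C)C#C[C@]1(CCC(C)=C)CO1 | intermediate (not isolated)
11 | (4S)-7-methyl-4-[(trimethylsilyl)ethynyl]octa-1,7-dien-4-ol | C[Si](C)(C)C#C[C@@](O)(CC=C)CCC(C)=C | intermediate
12 | (1S)-4-methyl-1-[(trimethylsilyl)ethynyl]cyclohex-3-en-1-ol | C[Si](C)(C)C#C[C@]1(O)CCC(C)=CC1 | intermediate (not isolated)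
13 | (1S)-1-ethynyl-4-methylcyclohex-3-en-1-ol | C#C[C@]1(O)CCC(C)=CC1 | intermediate
14 | (1S,3S,6R)-3-ethynyl-6-methyl-7-oxabicyclo[4.1.0]heptan-3-ol (epoxide cis to OH) | C#C[C@]1(O)CC[C@@]2(C)O[C@H]2C1 | intermediate
15 | triethyl{[(1S,3S,6R)-3-ethynyl-6-methyl-7-oxabicyclo[4.1.0]heptan-3-yl]oxy}silane | C#C[C@]1(O[Si](CC)(CC)CC)CC[C@@]2(C)O[C@H]2C1 | intermediate
16 | (1R,2R,4S)-2-chloro-4-ethynyl-1-methyl-4-[(triethylsilyl)oxy]cyclohexan-1-ol | C#C[C@]1(O[Si](CC)(CC)CC)CC[C@@](C)(O)[C@H](Cl)C1 | intermediate
17 | {[(1S,3R,4R)-4-bromo-3-chloro-1-ethynyl-4-methylcyclohexyl]oxy}triethylsilane | C#C[C@]1(O[Si](CC)(CC)CC)CC[C@@](C)(Br)[C@H](Cl)C1 | intermediate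
18 | 2-methylprop-2-enal | C=C(C)C=O | starting material
19 | ethenylmagnesium bromide | C=C[Mg]Br | starting material
20 | 2-methylpenta-1,4-dien-3-ol (racemic) | C=CC(O)C(C)=C | intermediate
21 | 6-{(1S,3R,4R)-4-bromo-3-chloro-4-methyl-1-[(triethylsilyl)oxy]cyclohexyl}-2-methylhepta-1,3,6-trien-3-ol (enol) | C=C(C)C(O)=CCC(=C)[C@]1(O[Si](CC)(CC)CC)CC[C@@](C)(Br)[C@H](Cl)C1 | intermediate (not isolated)
22 | 6-{(1S,3R,4R)-4-bromo-3-chloro-4-methyl-1-[(triethylsilyl)oxy]cyclohexyl}-2-methylhepta-1,6-dien-3-one | C=C(C)C(=O)CCC(=C)[C@]1(O[Si](CC)(CC)CC)CC[C@@](C)(Br)[C@H](Cl)C1 | intermediate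
23 | (3R)-6-{(1S,3R,4R)-4-bromo-3-chloro-4-methyl-1-[(triethylsilyl)oxy]cyclohexyl}-2-methylhepta-1,6-dien-3-ol | C=C(C)[C@H](O)CCC(=C)[C@]1(O[Si](CC)(CC)CC)CC[C@@](C)(Br)[C@H](Cl)C1 | intermediate
24 | (1S,3R,4R)-4-bromo-3-chloro-1-[(5R)-5-hydroxy-6-methylhepta-1,6-dien-2-yl]-4-methylcyclohexan-1-ol | C=C(C)[C@H](O)CCC(=C)[C@]1(O)CC[C@@](C)(Br)[C@H](Cl)C1 | target

**Step count and risks**

Total step count: 12. Longest linear sequence: 11 steps (steps 1–8 and 10–12; step 9 makes the coupling partner 20).

Steps most likely to fail:

1. Step 8 (retentive bromination of the tertiary alcohol). What may go wrong: elimination instead of substitution; capture of an open C4 cation without chlorine bridging, which would scramble the configuration at C4; migration of chlorine to C4 with bromide entering at C5; loss of the silyl ether followed by ether formation across the ring. Fallback (addition to an alkene instead of substitution of an alcohol): it sets out from 16 and comes back at 17. Compound 16 is dehydrated on purpose with the Burgess reagent (benzene, 50 °C), which should give the exocyclic alkene {[(1S,3R)-3-chloro-1-ethynyl-4-methylidenecyclohexyl]oxy}triethylsilane F1 together with the ring alkene {[(1S,5R)-5-chloro-1-ethynyl-4-methylcyclohex-3-en-1-yl]oxy}triethylsilane F2. The mixture is then treated with anhydrous HBr in CH2Cl2 at −78 °C (Markovnikov hydrobromination); both alkenes are protonated to the same tertiary C4 cation next to the axial chlorine, and bromide should add anti to chlorine to give 17.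

2. Step 3 (key step). What may go wrong: slow closure of the magnesium alkoxide onto the tosylate, so that the second nucleophile meets the sulfonate instead of an oxirane; BF3-induced rearrangement of the propargylic oxirane; direct displacement of the tosylate by the first nucleophile, which would invert the role of the two arms and erode the enantiomeric purity. Fallback (stepwise, with a sulfone-stabilised vinyl anion equivalent and no Lewis acid): it sets out from 5 and 6 and comes back at 13. The reaction is stopped after the first addition and the relay, and oxirane 10 is isolated. Compound 10 is opened with the lithium derivative of phenyl 2-(trimethylsilyl)ethyl sulfone (n-BuLi, THF, −78 → 0 °C) to give (4S)-7-methyl-2-(phenylsulfonyl)-1-(trimethylsilyl)-4-[(trimethylsilyl)ethynyl]oct-7-en-4-ol F3 (both epimers at the sulfonyl carbon). Bu4NF (THF, 50 °C) then eliminates sulfinate and the β-silyl group to unveil the vinyl group and at the same time cleaves the alkynyl silane, giving (4S)-4-ethynyl-7-methylocta-1,7-dien-4-ol F4. Ring-closing metathesis under the conditions of step 4 (without the methanolysis) returns 13.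

3. Step 10 (alkyne/allylic alcohol coupling). What may go wrong: C–C bond formation at the terminal instead of the internal alkyne carbon (linear isomer); deactivation of the cationic ruthenium catalyst by halide abstraction from the tertiary bromide; redox isomerisation of 20 instead of coupling. Fallback (cross-coupling of a 2-haloalkene): it sets out from 17 and comes back at 22. Bromoboration of the alkyne with B-bromo-9-borabicyclo[3.3.1]nonane (CH2Cl2, −78 → 0 °C) and protonolysis with acetic acid gives {[(1S,3R,4R)-4-bromo-1-(1-bromoethenyl)-3-chloro-4-methylcyclohexyl]oxy}triethylsilane F5. Negishi coupling with [2-(1,3-dioxolan-2-yl)ethyl]zinc bromide (Pd(PPh3)4 cat., THF, 23 °C) gives {[(1S,3R,4R)-4-bromo-3-chloro-1-[4-(1,3-dioxolan-2-yl)but-1-en-2-yl]-4-methylcyclohexyl]oxy}triethylsilane F6. Acetal hydrolysis (pyridinium 4-methylbenzenesulfonate, acetone/water) gives 4-{(1S,3R,4R)-4-bromo-3-chloro-4-methyl-1-[(triethylsilyl)oxy]cyclohexyl}pent-4-enal F7. Nozaki–Hiyama–Kishi addition of 2-bromopropene (CrCl2, NiCl2 cat., DMF) gives 6-{(1S,3R,4R)-4-bromo-3-chloro-4-methyl-1-[(triethylsilyl)oxy]cyclohexyl}-2-methylhepta-1,6-dien-3-ol F8 as both carbinol epimers. Dess–Martin oxidation then gives 22, from which steps 11 and 12 follow unchanged.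

Further compounds
F1 | step 8 | {[(1S,3R)-3-chloro-1-ethynyl-4-methylidenecyclohexyl]oxy}triethylsilane | C#C[C@]1(O[Si](CC)(CC)CC)CCC(=C)[C@H](Cl)C1
F2 | step 8 | {[(1S,5R)-5-chloro-1-ethynyl-4-methylcyclohex-3-en-1-yl]oxy}triethylsilane | C#C[C@]1(O[Si](CC)(CC)CC)CC=C(C)[C@H](Cl)C1
F3 | step 3 | (4S)-7-methyl-2-(phenylsulfonyl)-1-(trimethylsilyl)-4-[(trimethylsilyl)ethynyl]oct-7-en-4-ol (both C2 epimers) | C[Si](C)(C)C#C[C@@](O)(CC(C[Si](C)(C)C)S(=O)(=O)c1ccccc1)CCC(C)=C
F4 | step 3 | (4S)-4-ethynyl-7-methylocta-1,7-dien-4-ol | C#C[C@@](O)(CC=C)CCC(C)=C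
F5 | step 10 | {[(1S,3R,4R)-4-bromo-1-(1-bromoethenyl)-3-chloro-4-methylcyclohexyl]oxy}triethylsilane | C=C(Br)[C@]1(O[Si](CC)(CC)CC)CC[C@@](C)(Br)[C@H](Cl)C1
F6 | step 10 | {[(1S,3R,4R)-4-bromo-3-chloro-1-[4-(1,3-dioxolan-2-yl)but-1-en-2-yl]-4-methylcyclohexyl]oxy}triethylsilane | C=C(CCC1OCCO1)[C@]2(O[Si](CC)(CC)CC)CC[C@@](C)(Br)[C@H](Cl)C2
F7 | step 10 | 4-{(1S,3R,4R)-4-bromo-3-chloro-4-methyl-1-[(triethylsilyl)oxy]cyclohexyl}pent-4-enal | C=C(CCC=O)[C@]1(O[Si](CC)(CC)CC)CC[C@@](C)(Br)[C@H](Cl)C1
F8 | step 10 | 6-{(1S,3R,4R)-4-bromo-3-chloro-4-methyl-1-[(triethylsilyl)oxy]cyclohexyl}-2-methylhepta-1,6-dien-3-ol (both C3 epimers) | C=C(C)C(O)CCC(=C)[C@]1(O[Si](CC)(CC)CC)CC[C@@](C)(Br)[C@H](Cl)C1
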